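## Structural features

The target is a linear trimer of three 2-(4-hydroxyphenyl)-7,8-dihydroxychroman (flavan) units, called top, middle and bottom here. C4 of the top unit is bonded to C6 of ring A of the middle unit and C4 of the middle unit to C6 of ring A of the bottom unit, which ends in a free C4 hydroxyl and is a flavan-3,4-diol. Each pyran ring carries three contiguous stereocentres (C2, C3, C4), nine in all: every unit is (2R,3R) with the C2 aryl group and the C3 oxygen cis, the C4 aryl bond of the top and middle units is trans to both (4S in the free target), and the bottom C4 hydroxyl is cis to the C3 hydroxyl (4R). Every C4 is benzylic to a ring A with oxygen ortho (O1) and para (C7–O), so the bottom C4–O bond and both C4–C6 bonds ionise in acid, the bottom C4–OH can be lost by hydrogenolysis, and the free 7,8-diols oxidise in base and air. The real difficulty is the repeated, controlled construction of a diarylmethine C4 next to a cis C2/C3 pair, because the 2,3-cis pattern is not the thermodynamic one and a ring A without a 5-oxygen is a poor nucleophile for cationic C4 arylation. The feature used is that C4, C3 and C2 of each pyran ring form a chain of three CH carbons, each with one substituent that can arrive as a nucleophile (aryl or O at C4, O at C3, aryl at C2), ending at O1, which can come from boron. C2 of the middle unit is therefore inserted as a CHCl unit between C3 (on boron) and the 4-benzyloxyphenyl nucleophile, and the C2–B bond later becomes C2–O1. All nine centres have the same spatial sense along the chain, so one enantiomer of a C2-symmetric diol on boron, (S,S), serves every insertion; each must give the (R)-α-chloride (Cl > C > B > H), which is the established sense for that diol.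

## Logic of the disconnections

40 ⇒ 39. The thirteen O–CH2Ph bonds are cut. Benzyl is the one group that survives carbenoids, Grignard reagents, alkoxides, alkaline peroxide, palladium coupling and NBS and leaves without acid or base. The gain is a single neutral final step. The demand is that hydrogenolysis stops at the O–CH2Ph bonds and spares the bottom C4–O bond.

39 ⇒ 38. The O1–C8a bond of the top unit is cut. It is the only pyran bond with no stereocentre at either end, so the three centres can be made on an open chain. The gain is a 1,3-diarylpropanol with an ortho bromide. The demand is an intramolecular C–O coupling of a secondary benzylic alcohol that beats β-hydride elimination.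

38 ⇒ 37 ⇒ 35 + 5 + 15. C2–O is traced to C2–B, then C2–C3 and C2–aryl are cut. C2 becomes the one-carbon unit of 5, stitched between the C3 boronic ester and the aryl group of 15. The gain is two skeletal bonds and one stereocentre in one operation. The demand is diol control at the first 1,2-shift and clean inversion at the second.

35 ⇒ 33 + 5. C3–C4 and C3–O are cut in the same way, with an alkoxide as the second nucleophile. The demand is displacement of a hindered α-chloride by oxygen without loss of HCl.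

33 ⇒ 30 + 8 + 9. C4–C6 (to the middle unit) and C4–C4a are cut. C4 is the CHCl carbon of 8, joined first to the metallated 30 and then to the aryl group of 9. Because the diol is C2-symmetric, aryl metal plus 8 gives the same ate complex as an arylboronic ester plus 5, which saves a borylation step. The demand is that the electron-rich benzylic chloride keeps its configuration until the second aryl group arrives.

30 ⇒ 29. C6–Br is cut. The demand is bromination at the one position that is ortho and para to oxygen.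

29 ⇒ 28 ⇒ 27 ⇒ 25 + 5 + 15. The same three cuts are made in the middle unit (O1–C8a; C2–O via C2–B; C2–C3 and C2–aryl). The last of these is the key disconnection, from 27 to 25, 5 and 15.

25 ⇒ 23 ⇒ 20 + 8 + 9. C3–O and C3–C4, then C4–C6 (to the bottom unit) and C4–C4a, as for the top unit.

20 ⇒ 19 ⇒ 18 ⇒ 17 ⇒ 13 ⇒ 11 ⇒ 9 + 8. The bottom unit falls to the same cycle. Its C4 nucleophile is an alkoxide instead of an aryl group, which gives the 3,4-cis diol as two benzyl ethers directly.

9 ⇒ 3 ⇒ 2 ⇒ 1; 8 ⇒ 5 + 6; 5 ⇒ 4; 15 ⇒ 14. Ring A of every unit comes from 1 by benzylation, para iodination and iodine–magnesium exchange. All nine pyran carbons come from 4 by way of 5, all boron-bound chirality from 6 (recovered at each oxidation), and every ring B from 14. The two organometallic reagents that recur in every cycle, 5 and 9, are each traced to one preparation of their own; the demand is that each is made cold and consumed at once.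

## Other disconnections considered

Alternative 1: The cut is C3–C4 of the top pyran ring. O1–C8a is already present as an aryl vinyl ether and C4 is held as the benzhydrol A1. In the forward step a confined chiral Brønsted acid would ionise A1 to the diarylmethyl cation, the terminal vinyl ether carbon (C3) would attack C4 in a 6-endo closure, and loss of a proton from C3 would give the 4H-chromene A2.
- In its favour: one catalytic step forms the ring and the C4 centre, the chirality source is substoichiometric, no carbenoid at −100 °C is needed, and O1–C8a needs no metal-catalysed coupling. On these points it is the better of the two.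
- Against it here: the cation is stabilised by two oxygenated rings and is long-lived, so face selection by a chiral counter-anion on a substrate with five existing stereocentres is uncertain. The acid can also ionise the bottom C4–O bond (hence the carbonate, which in turn excludes organometallic steps) and the existing C4–C6 bond. A2 still lacks the C2 aryl group and the C3 oxygen, which would be added to the enol ether under substrate control.
- Comparison: on structure, A2 fixes one of three centres where the chosen plan fixes all three with one reagent. On mechanism, the acid-driven cationic path threatens the acid-labile bonds that the boron-centred path leaves alone. On step economy it is about equal at best: three steps to A1, the cyclisation, then four or more for C2 and C3, against six per unit (reagent preparations aside).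

Alternative 2: The cut is C4–C4a and O1–C2 of the top unit; ring A of that unit is grown from A4 (cyclohexane-1,2-dione) instead of being taken from an arene. A diarylprolinol silyl ether would turn the enal A3 into an iminium ion, the enol carbon of A4 would add to the β-carbon (C4), and the enol oxygen would close on the aldehyde carbon to give the lactol A5.
- In its favour: a well-known organocatalytic Michael–hemiacetalisation type, near room temperature, metal-free, tolerant of benzyl ethers and an acetal, with catalyst control at C4. In mildness and cost of the chirality source it is the better.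
- Against it here: A5 is far from the target in oxidation pattern. Its carbocycle must be dehydrogenated and given the C7 oxygen, C3 has no oxygen, C2 has no aryl group, and C2 and C3 would be set later under substrate control. The β-substituent of A3 is a very large ortho-substituted aryl group, which slows iminium addition.
- Comparison: on structure it rebuilds a benzene ring that cheap arenes supply. On mechanism it is equal in reliability for C4 and weaker for C2 and C3. On step economy it is clearly longer, an estimated ten or more steps per unit.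

Alternative 3: The cut is O1–C2 and C3–O of the top unit. The retron is the 2,3-dihydrobenzofuran A6, whose ring oxygen sits on the future C3 and whose side chain carries the future C2 as a mesylate. Zn(OAc)2 would assist loss of mesylate with participation of the ring oxygen, and acetate would open the bridged oxonium ion at C3 to give the ring-expanded chroman A7.
- In its favour: a stereospecific double inversion under nearly neutral conditions; the 4'-pivalate damps benzylic cation formation; the key step is the last skeletal event and gives the whole protected trimer without a C–O cross-coupling. It equals the chosen plan in stereospecificity and is better in the mildness of the final ring-forming step.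
- Against it here: it creates no stereocentre from an achiral carbon, so C4, C3 and C2 must already be present in A6, and the stereocontrolled synthesis of such a dihydrobenzofuran carrying the dimer is the unsolved part. Acetate may open the oxonium ion at the benzylic C2 instead, which returns a dihydrobenzofuran. The acetate and pivalate need a basic or hydride removal on a base-sensitive skeleton.
- Comparison: on structure the problem is moved, not solved. On mechanism the two are equal (stereospecific shifts; substrate control against reagent control). On step economy it is no shorter, because A6 needs its own multi-step synthesis for each upper unit.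

Key step: step 15

Remark: 1, 4, 6 and 14 are taken as commercial; ring A comes from 1 because no acetyl carbon is needed once C4 comes from 4.
Remark: the bottom 3,4-diol is carried as two benzyl ethers, not as an isopropylidene acetal, so that it arises from the same insertion cycle and no acid is needed next to the ionisable bottom C4–O bond at the end.
Remark: reagents 5 and 9 cannot be stored; steps 3 and 5 describe their preparation once, and each is run again, unchanged and on the scale needed, directly before every later step that lists 5 or 9 as a reactant.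
Remark: tetracoordinate boron ate complexes are short-lived and are described in the Why lines; the α-chloro boronic esters and aryllithium compounds made in the flask are numbered.
Remark: abbreviations in names: Bn = benzyl; ArBr = 3,4-bis(benzyloxy)-2-bromophenyl; BnOAr = 4-(benzyloxy)phenyl; Bdch = (4S,5S)-4,5-dicyclohexyl-1,3,2-dioxaborolan-2-yl; Bot = (2R,3R,4R)-3,4,7,8-tetrakis(benzyloxy)-2-[4-(benzyloxy)phenyl]chroman-6-yl; Dim = the 6-yl group of the middle unit of 29; flavan numbering throughout.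

## Steps

Step 1
Reactants: 1 3-bromobenzene-1,2-diol
Product: 2 1,2-bis(benzyloxy)-3-bromobenzene
Conditions: BnBr, K2CO3, DMF, 60 °C
Reagents that add atoms: benzyl bromide BrCc1ccccc1
Why: Williamson etherification of both phenols; no stereocentre is involved.

Step 2
Reactants: 2 1,2-bis(benzyloxy)-3-bromobenzene
Product: 3 1,2-bis(benzyloxy)-3-bromo-4-iodobenzene
Conditions: NIS, TFA (cat.), MeCN, 0 °C → rt
Reagents that add atoms: N-iodosuccinimide O=C1CCC(=O)N1I
Why: Electrophilic aromatic iodination; the unhindered 1-benzyloxy group directs para (C4, beside Br), while the 2-benzyloxy group, flanked on both sides, is twisted out of conjugation, as in the para-selective halogenation of other 3-substituted 1,2-dialkoxybenzenes.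

Step 3
Reactants: 4 dichloromethane
Product: 5 (dichloromethyl)lithium (THF solution held at −100 °C and used at once)
Conditions: nBuLi (hexanes), THF, −100 °C, 30 min
Reagents that add atoms: n-butyllithium [Li]CCCC
Why: Deprotonation of an excess of 4 by nBuLi at −100 °C gives the carbenoid, which survives only at that temperature. The cold solution is consumed in the same flask, and the preparation is repeated before each of steps 4, 7, 9, 14, 15, 20 and 21.

Step 4
Reactants: 5 (dichloromethyl)lithium; 6 (1S,2S)-1,2-dicyclohexylethane-1,2-diol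
Product: 8 (4S,5S)-4,5-dicyclohexyl-2-(dichloromethyl)-1,3,2-dioxaborolane, via dimethyl (dichloromethyl)boronate 7 (not isolated)
Conditions: B(OMe)3, THF, −100 °C → rt; HCl (Et2O), 0 °C; then 6, Et2O, rt
Reagents that add atoms: trimethyl borate COB(OC)OC
Why: B(OMe)3 traps the carbenoid as a borate, protonolysis gives 7, and transesterification with the 1,2-diol gives the dioxaborolane; this is the standard route to (dichloromethyl)boronic esters.

Step 5
Reactants: 3 1,2-bis(benzyloxy)-3-bromo-4-iodobenzene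
Product: 9 [3,4-bis(benzyloxy)-2-bromophenyl]magnesium chloride (THF solution held at −40 °C and used at once)
Conditions: iPrMgCl·LiCl, THF, −40 °C, 1 h
Reagents that add atoms: isopropylmagnesium chloride–lithium chloride complex CC(C)[Mg]Cl.[Li+].[Cl-]
Why: Iodine–magnesium exchange is far faster at the C–I bond than at the C–Br bond, and the ortho-bromoaryl Grignard reagent does not eliminate to an aryne below about −20 °C. The solution is not stored, and the exchange is repeated before each of steps 6, 13 and 19.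

Step 6
Reactants: 9 [3,4-bis(benzyloxy)-2-bromophenyl]magnesium chloride; 8 (4S,5S)-4,5-dicyclohexyl-2-(dichloromethyl)-1,3,2-dioxaborolane
Product: 11 (S)-ArBr-CH(OBn)-Bdch (bottom C4 set), via α-chloro boronic ester 10 (not isolated)
Conditions: 8, THF, −78 °C; ZnCl2, −78 °C → rt; then BnOLi (BnOH, nBuLi), THF/DMSO, 0 °C → rt
Reagents that add atoms: benzyl alcohol OCc1ccccc1
Why: Compound 9 adds to boron of 8 to give the same ate complex that an arylboronic ester and 5 would give, and the ZnCl2-assisted 1,2-aryl shift (Matteson homologation) gives the (R)-chloride 10 under control of the (S,S)-diol. Benzyloxide then adds to boron and migrates to carbon with inversion, which sets the bottom C4 centre.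

Step 7
Reactants: 11 (S)-ArBr-CH(OBn)-Bdch; 5 (dichloromethyl)lithium
Product: 13 (1S,2R)-ArBr-CH(OBn)-CH(OBn)-Bdch (bottom C3 set), via α-chloro boronic ester 12 (not isolated)
Conditions: 11 added to 5, THF, −100 °C; ZnCl2, −100 °C → rt; then BnOLi (BnOH, nBuLi), THF/DMSO, 0 °C → rt
Reagents that add atoms: benzyl alcohol OCc1ccccc1
Why: Matteson homologation of an α-alkoxy boronic ester: C4 migrates from boron to the carbenoid carbon with retention and the (S,S)-diol selects the chloride that leaves, giving the (R)-chloride 12. Benzyloxide displaces chloride through the ate complex with inversion and sets C3 erythro to C4, the later 3,4-cis pair.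

Step 8
Reactants: 14 1-(benzyloxy)-4-bromobenzene
Product: 15 [4-(benzyloxy)phenyl]magnesium bromide (titrated THF solution)
Conditions: Mg, I2 (cat.), THF, 40 °C
Reagents that add atoms: magnesium [Mg]
Why: Grignard formation by insertion of magnesium into the aryl bromide; the solution is stable and serves steps 9, 15 and 21.

Step 9
Reactants: 13 (1S,2R)-ArBr-CH(OBn)-CH(OBn)-Bdch; 5 (dichloromethyl)lithium; 15 [4-(benzyloxy)phenyl]magnesium bromide
Product: 17 (1R,2S,3R)-ArBr-CH(OBn)-CH(OBn)-CH(BnOAr)-Bdch (bottom C2 set), via α-chloro boronic ester 16 (not isolated)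
Conditions: 13 added to 5, THF, −100 °C; ZnCl2, −100 °C → rt; then 15, −78 °C → rt
Reagents that add atoms: none
Why: The same three-component Matteson homologation as the key step, on the small fragment: C3 migrates with retention to give the (R)-chloride 16, then the aryl group of 15 migrates from boron to C2 with inversion. This sets C2 and rehearses step 15.

Step 10
Reactants: 17 (1R,2S,3R)-ArBr-CH(OBn)-CH(OBn)-CH(BnOAr)-Bdch
Product: 18 (1R,2S,3R)-2,3-bis(benzyloxy)-1-[4-(benzyloxy)phenyl]-3-ArBr-propan-1-ol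
Conditions: H2O2 (30% aq.), NaOH, THF, 0 °C → rt
Reagents that add atoms: hydrogen peroxide OO
Why: Alkaline peroxide oxidation of the C–B bond: hydroperoxide adds to boron and C2 migrates from boron to oxygen with retention; the diol 6 is recovered.

Step 11
Reactants: 18 (1R,2S,3R)-2,3-bis(benzyloxy)-1-[4-(benzyloxy)phenyl]-3-ArBr-propan-1-ol
Product: 19 (2R,3R,4R)-3,4,7,8-tetrakis(benzyloxy)-2-[4-(benzyloxy)phenyl]chromane (bottom unit; 2,3-cis-3,4-cis)
Conditions: Pd(OAc)2 (cat.), 2-(di-tert-butylphosphino)-1,1'-binaphthyl, Cs2CO3, toluene, 80 °C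
Reagents that add atoms: none
Why: Intramolecular Buchwald–Hartwig etherification: zerovalent palladium inserts into the C–Br bond, the alkoxide binds, and the bulky di-tert-butyl biaryl phosphine makes C–O reductive elimination faster than β-hydride elimination. The six-membered ring closes with no change at C2, C3 or C4.

Step 12
Reactants: 19 (2R,3R,4R)-3,4,7,8-tetrakis(benzyloxy)-2-[4-(benzyloxy)phenyl]chromane
Product: 20 (2R,3R,4R)-3,4,7,8-tetrakis(benzyloxy)-2-[4-(benzyloxy)phenyl]-6-bromochromane (Bot-Br)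
Conditions: NBS, MeCN/CH2Cl2, −20 → 0 °C, dark
Reagents that add atoms: N-bromosuccinimide O=C1CCC(=O)N1Br
Why: Electrophilic aromatic bromination; C6 is para to O1 and ortho to the 7-benzyloxy group and is the most activated position, while C5 is only para to the twisted 8-benzyloxy group and ring B is a less activated mono-ether.

Step 13
Reactants: 20 Bot-Br; 8 (4S,5S)-4,5-dicyclohexyl-2-(dichloromethyl)-1,3,2-dioxaborolane; 9 [3,4-bis(benzyloxy)-2-bromophenyl]magnesium chloride
Product: 23 (S)-Bot-CH(ArBr)-Bdch (middle C4 set), via aryllithium 21 (not isolated), via α-chloro boronic ester 22 (not isolated)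
Conditions: 20, nBuLi, THF, −78 °C; 8, −78 °C; ZnCl2, → rt; then 9 (excess), −78 → 0 °C
Reagents that add atoms: none
Why: Bromine–lithium exchange gives 21, which adds to boron of 8; the ZnCl2-assisted aryl shift gives the (R)-chloride 22 under control of the (S,S)-diol, and 9 then transfers its aryl group from boron to carbon with inversion (Matteson homologation with Grignard displacement). This sets C4 of the middle unit with both aryl groups in place.

Step 14
Reactants: 23 (S)-Bot-CH(ArBr)-Bdch; 5 (dichloromethyl)lithium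
Product: 25 (1S,2S)-Bot-CH(ArBr)-CH(OBn)-Bdch (middle C3 set; C1 on boron), via α-chloro boronic ester 24 (not isolated)
Conditions: 23 added to 5, THF, −100 °C; ZnCl2, −100 °C → rt; then BnOLi (BnOH, nBuLi), THF/DMSO, 0 °C → rt
Reagents that add atoms: benzyl alcohol OCc1ccccc1
Why: Matteson homologation as in step 7: the diarylmethyl carbon C4 migrates with retention to give the (R)-chloride 24, and benzyloxide displaces chloride with inversion, setting C3 trans to the C4 aryl bond of the later ring.

Step 15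
Reactants: 25 (1S,2S)-Bot-CH(ArBr)-CH(OBn)-Bdch; 5 (dichloromethyl)lithium; 15 [4-(benzyloxy)phenyl]magnesium bromide
Product: 27 (1R,2S,3S)-Bot-CH(ArBr)-CH(OBn)-CH(BnOAr)-Bdch (middle C2 set; C1 on boron), via α-chloro boronic ester 26 (not isolated)
Conditions: 25 added to 5, THF, −100 °C; ZnCl2, −100 °C → rt; then 15, −78 °C → rt
Reagents that add atoms: none
Why: Compound 5, generated from 4 at −100 °C as in step 3 directly before use, adds to the trigonal boron of 25 to give a tetracoordinate ate complex. ZnCl2 binds one chloride and one dioxaborolane oxygen, and C3 migrates from boron to the carbenoid carbon anti-periplanar to the departing chloride with retention at C3; this forms C2–C3 and gives the α-chloro boronic ester 26. The two chlorides of the ate complex are diastereotopic, and the C2-symmetric (S,S)-diol makes loss of one of them strongly preferred, which fixes 26 as the (1R)-chloride; the centres at C3 and C4 are spectators because the selecting element sits on boron. The aryl Grignard reagent 15 then adds to boron of 26 and its aryl group migrates to C2 with inversion, displacing the second chloride and forming C2–aryl, so the single new stereocentre of 27 is set by the diol and passed on by two stereospecific 1,2-shifts. No ring closes in this step. The closest known reaction type is the Matteson asymmetric homologation of α-alkoxy boronic esters with (dichloromethyl)lithium followed by Grignard displacement. The step needs chemoselectivity for boron over the aryl bromide and the benzyl ethers, which the low temperature and the Lewis acidity of the boronic ester secure, and it needs α-chloride displacement to outrun β-elimination of the C3 benzyloxy group from the ate complexes, which the much better leaving group on the α-carbon secures. Zinc-bound chloride does not re-attack, so 26, a non-benzylic secondary chloride, should keep its configuration until 15 is added.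

Step 16
Reactants: 27 (1R,2S,3S)-Bot-CH(ArBr)-CH(OBn)-CH(BnOAr)-Bdch
Product: 28 (1R,2R,3S)-2-(benzyloxy)-1-[4-(benzyloxy)phenyl]-3-ArBr-3-Bot-propan-1-ol
Conditions: H2O2 (30% aq.), NaOH, THF, 0 °C → rt
Reagents that add atoms: hydrogen peroxide OO
Why: Alkaline peroxide oxidation of the benzylic C–B bond with retention at C2; the β-benzyloxy boronic ester is oxidised at once so that it cannot eliminate, and 6 is recovered.

Step 17
Reactants: 28 (1R,2R,3S)-2-(benzyloxy)-1-[4-(benzyloxy)phenyl]-3-ArBr-3-Bot-propan-1-ol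
Product: 29 protected dimer: (2R,3R)-3,7,8-tris(benzyloxy)-2-[4-(benzyloxy)phenyl]chroman-4-yl (middle unit; C4 bond trans to O3 and to the C2 aryl group) bonded through C4 to C6 of the bottom unit 19
Conditions: Pd(OAc)2 (cat.), 2-(di-tert-butylphosphino)-1,1'-binaphthyl, Cs2CO3, toluene, 80 °C
Reagents that add atoms: none
Why: Intramolecular Buchwald–Hartwig etherification as in step 11; O1–C8a of the middle unit forms and the pyran ring closes without touching C2, C3 or C4.

Step 18
Reactants: 29 protected dimer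
Product: 30 Dim-Br (29 brominated at C6 of the middle unit)
Conditions: NBS, MeCN/CH2Cl2, −20 → 0 °C, dark
Reagents that add atoms: N-bromosuccinimide O=C1CCC(=O)N1Br
Why: Electrophilic aromatic bromination; C6 of the middle unit is the only free position both para to a ring oxygen and ortho to a benzyloxy group, while C5 of the bottom unit is flanked by two substituents and the B rings are mono-ethers.

Step 19
Reactants: 30 Dim-Br; 8 (4S,5S)-4,5-dicyclohexyl-2-(dichloromethyl)-1,3,2-dioxaborolane; 9 [3,4-bis(benzyloxy)-2-bromophenyl]magnesium chloride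
Product: 33 (S)-Dim-CH(ArBr)-Bdch (top C4 set), via aryllithium 31 (not isolated), via α-chloro boronic ester 32 (not isolated)
Conditions: 30, nBuLi, THF, −78 °C; 8, −78 °C; ZnCl2, → rt; then 9 (excess), −78 → 0 °C
Reagents that add atoms: none
Why: As step 13: bromine–lithium exchange, addition of 31 to boron of 8, diol-controlled aryl shift to the (R)-chloride 32 and aryl transfer from 9 with inversion (Matteson homologation) set C4 of the top unit.

Step 20
Reactants: 33 (S)-Dim-CH(ArBr)-Bdch; 5 (dichloromethyl)lithium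
Product: 35 (1S,2S)-Dim-CH(ArBr)-CH(OBn)-Bdch (top C3 set), via α-chloro boronic ester 34 (not isolated)
Conditions: 33 added to 5, THF, −100 °C; ZnCl2, −100 °C → rt; then BnOLi (BnOH, nBuLi), THF/DMSO, 0 °C → rt
Reagents that add atoms: benzyl alcohol OCc1ccccc1
Why: Matteson homologation as in step 14: C4 migrates with retention to the (R)-chloride 34 and benzyloxide displaces chloride with inversion to set C3.

Step 21
Reactants: 35 (1S,2S)-Dim-CH(ArBr)-CH(OBn)-Bdch; 5 (dichloromethyl)lithium; 15 [4-(benzyloxy)phenyl]magnesium bromide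
Product: 37 (1R,2S,3S)-Dim-CH(ArBr)-CH(OBn)-CH(BnOAr)-Bdch (top C2 set), via α-chloro boronic ester 36 (not isolated)
Conditions: 35 added to 5, THF, −100 °C; ZnCl2, −100 °C → rt; then 15, −78 °C → rt
Reagents that add atoms: none
Why: Repeat of the key Matteson homologation with Grignard displacement: C3 migrates with retention to the (R)-chloride 36 and the aryl group of 15 migrates to C2 with inversion, the diol again setting C2.

Step 22
Reactants: 37 (1R,2S,3S)-Dim-CH(ArBr)-CH(OBn)-CH(BnOAr)-Bdch
Product: 38 (1R,2R,3S)-2-(benzyloxy)-1-[4-(benzyloxy)phenyl]-3-ArBr-3-Dim-propan-1-ol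
Conditions: H2O2 (30% aq.), NaOH, THF, 0 °C → rt
Reagents that add atoms: hydrogen peroxide OO
Why: Alkaline peroxide oxidation of C–B to C–OH with retention at C2; 6 is recovered.

Step 23
Reactants: 38 (1R,2R,3S)-2-(benzyloxy)-1-[4-(benzyloxy)phenyl]-3-ArBr-3-Dim-propan-1-ol
Product: 39 protected trimer (thirteen benzyl ethers): top unit (2R,3R)-3,7,8-tris(benzyloxy)-2-[4-(benzyloxy)phenyl]chroman-4-yl bonded through C4 (trans to O3) to C6 of the middle unit of 29
Conditions: Pd(OAc)2 (cat.), 2-(di-tert-butylphosphino)-1,1'-binaphthyl, Cs2CO3, toluene, 80 °C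
Reagents that add atoms: none
Why: Intramolecular Buchwald–Hartwig etherification as in steps 11 and 17; the top pyran ring closes with all nine stereocentres unchanged.

Step 24
Reactants: 39 protected trimer
Product: 40 target: top and middle units (2R,3R,4S)-2-(4-hydroxyphenyl)chroman-3,7,8-triol-4-yl linked C4→C6; bottom unit (2R,3R,4R)-2-(4-hydroxyphenyl)chroman-3,4,7,8-tetrol
Conditions: H2 (1 atm), Pd(OH)2/C, THF/MeOH, rt
Reagents that add atoms: none
Why: Hydrogenolysis of thirteen benzyl ethers under neutral conditions; the ring benzylic C–O bonds (C2–O1, bottom C4–O) are secondary and hindered and cleave far more slowly than O–CH2Ph, as in debenzylations that keep the benzylic hydroxyl of catecholamine-type 4-hydroxybenzyl alcohols. No stereocentre is touched.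

## Compound list

1 | 3-bromobenzene-1,2-diol | Oc1cccc(Br)c1O | starting material
2 | 1,2-bis(benzyloxy)-3-bromobenzene | Brc1cccc(OCc2ccccc2)c1OCc1ccccc1 | intermediate
3 | 1,2-bis(benzyloxy)-3-bromo-4-iodobenzene | Ic1ccc(OCc2ccccc2)c(OCc2ccccc2)c1Br | intermediate
4 | dichloromethane | ClCCl | starting material
5 | (dichloromethyl)lithium | [Li]C(Cl)Cl | intermediate
6 | (1S,2S)-1,2-dicyclohexylethane-1,2-diol | O[C@@H](C1CCCCC1)[C@@H](O)C1CCCCC1 | starting material
7 | dimethyl (dichloromethyl)boronate | COB(OC)C(Cl)Cl | intermediate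
8 | (4S,5S)-4,5-dicyclohexyl-2-(dichloromethyl)-1,3,2-dioxaborolane | ClC(Cl)B1O[C@@H](C2CCCCC2)[C@H](C2CCCCC2)O1 | intermediate
9 | [3,4-bis(benzyloxy)-2-bromophenyl]magnesium chloride | Cl[Mg]c1ccc(OCc2ccccc2)c(OCc2ccccc2)c1Br | intermediate
10 | (4S,5S)-2-{(R)-[3,4-bis(benzyloxy)-2-bromophenyl](chloro)methyl}-4,5-dicyclohexyl-1,3,2-dioxaborolane | Cl[C@@H](c1ccc(OCc2ccccc2)c(OCc2ccccc2)c1Br)B1O[C@@H](C2CCCCC2)[C@H](C2CCCCC2)O1 | intermediate
11 | (4S,5S)-2-{(S)-(benzyloxy)[3,4-bis(benzyloxy)-2-bromophenyl]methyl}-4,5-dicyclohexyl-1,3,2-dioxaborolane | B1(O[C@@H](C2CCCCC2)[C@H](C2CCCCC2)O1)[C@H](OCc1ccccc1)c1ccc(OCc2ccccc2)c(OCc2ccccc2)c1Br | intermediate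
12 | (4S,5S)-2-{(1R,2R)-2-(benzyloxy)-2-[3,4-bis(benzyloxy)-2-bromophenyl]-1-chloroethyl}-4,5-dicyclohexyl-1,3,2-dioxaborolane | Cl[C@H](B1O[C@@H](C2CCCCC2)[C@H](C2CCCCC2)O1)[C@H](OCc1ccccc1)c1ccc(OCc2ccccc2)c(OCc2ccccc2)c1Br | intermediate
13 | (4S,5S)-2-{(1S,2R)-1,2-bis(benzyloxy)-2-[3,4-bis(benzyloxy)-2-bromophenyl]ethyl}-4,5-dicyclohexyl-1,3,2-dioxaborolane | B1(O[C@@H](C2CCCCC2)[C@H](C2CCCCC2)O1)[C@H](OCc1ccccc1)[C@H](OCc1ccccc1)c1ccc(OCc2ccccc2)c(OCc2ccccc2)c1Br | intermediate
14 | 1-(benzyloxy)-4-bromobenzene | Brc1ccc(OCc2ccccc2)cc1 | starting material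
15 | [4-(benzyloxy)phenyl]magnesium bromide | Br[Mg]c1ccc(OCc2ccccc2)cc1 | intermediate
16 | (4S,5S)-2-{(1R,2R,3R)-2,3-bis(benzyloxy)-3-[3,4-bis(benzyloxy)-2-bromophenyl]-1-chloropropyl}-4,5-dicyclohexyl-1,3,2-dioxaborolane | Cl[C@H](B1O[C@@H](C2CCCCC2)[C@H](C2CCCCC2)O1)[C@H](OCc1ccccc1)[C@H](OCc1ccccc1)c1ccc(OCc2ccccc2)c(OCc2ccccc2)c1Br | intermediate
17 | (4S,5S)-2-{(1R,2S,3R)-2,3-bis(benzyloxy)-1-[4-(benzyloxy)phenyl]-3-[3,4-bis(benzyloxy)-2-bromophenyl]propyl}-4,5-dicyclohexyl-1,3,2-dioxaborolane | C(c1ccccc1)Oc1ccc(cc1)[C@@H](B1O[C@@H](C2CCCCC2)[C@H](C2CCCCC2)O1)[C@H](OCc1ccccc1)[C@H](OCc1ccccc1)c1ccc(OCc2ccccc2)c(OCc2ccccc2)c1Br | intermediate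
18 | (1R,2S,3R)-2,3-bis(benzyloxy)-1-[4-(benzyloxy)phenyl]-3-[3,4-bis(benzyloxy)-2-bromophenyl]propan-1-ol | O[C@H](c1ccc(OCc2ccccc2)cc1)[C@H](OCc1ccccc1)[C@H](OCc1ccccc1)c1ccc(OCc2ccccc2)c(OCc2ccccc2)c1Br | intermediate
19 | (2R,3R,4R)-3,4,7,8-tetrakis(benzyloxy)-2-[4-(benzyloxy)phenyl]chromane (2,3-cis-3,4-cis) | c1cc2c(c(OCc3ccccc3)c1OCc1ccccc1)O[C@H](c1ccc(OCc3ccccc3)cc1)[C@H](OCc1ccccc1)[C@@H]2OCc1ccccc1 | intermediate
20 | (2R,3R,4R)-3,4,7,8-tetrakis(benzyloxy)-2-[4-(benzyloxy)phenyl]-6-bromochromane (Bot-Br) | Brc1cc2c(c(OCc3ccccc3)c1OCc1ccccc1)O[C@H](c1ccc(OCc3ccccc3)cc1)[C@H](OCc1ccccc1)[C@@H]2OCc1ccccc1 | intermediate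
21 | Bot-Li (6-lithio derivative of 19) | [Li]c1cc2c(c(OCc3ccccc3)c1OCc1ccccc1)O[C@H](c1ccc(OCc3ccccc3)cc1)[C@H](OCc1ccccc1)[C@@H]2OCc1ccccc1 | intermediate
22 | (R)-Bot-CHCl-Bdch | Cl[C@H](B1O[C@@H](C2CCCCC2)[C@H](C2CCCCC2)O1)c1cc2c(c(OCc3ccccc3)c1OCc1ccccc1)O[C@H](c1ccc(OCc3ccccc3)cc1)[C@H](OCc1ccccc1)[C@@H]2OCc1ccccc1 | intermediate
23 | (S)-Bot-CH(ArBr)-Bdch | B1(O[C@@H](C2CCCCC2)[C@H](C2CCCCC2)O1)[C@@H](c1cc2c(c(OCc3ccccc3)c1OCc1ccccc1)O[C@H](c1ccc(OCc3ccccc3)cc1)[C@H](OCc1ccccc1)[C@@H]2OCc1ccccc1)c1ccc(OCc2ccccc2)c(OCc2ccccc2)c1Br | intermediate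
24 | (1R,2S)-Bot-CH(ArBr)-CHCl-Bdch (C1 = CHCl) | Cl[C@H](B1O[C@@H](C2CCCCC2)[C@H](C2CCCCC2)O1)[C@@H](c1cc2c(c(OCc3ccccc3)c1OCc1ccccc1)O[C@H](c1ccc(OCc3ccccc3)cc1)[C@H](OCc1ccccc1)[C@@H]2OCc1ccccc1)c1ccc(OCc2ccccc2)c(OCc2ccccc2)c1Br | intermediate
25 | (1S,2S)-Bot-CH(ArBr)-CH(OBn)-Bdch (C1 on boron; key-step precursor) | B1(O[C@@H](C2CCCCC2)[C@H](C2CCCCC2)O1)[C@H](OCc1ccccc1)[C@@H](c1cc2c(c(OCc3ccccc3)c1OCc1ccccc1)O[C@H](c1ccc(OCc3ccccc3)cc1)[C@H](OCc1ccccc1)[C@@H]2OCc1ccccc1)c1ccc(OCc2ccccc2)c(OCc2ccccc2)c1Br | intermediate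
26 | (1R,2R,3S)-Bot-CH(ArBr)-CH(OBn)-CHCl-Bdch (C1 = CHCl) | Cl[C@H](B1O[C@@H](C2CCCCC2)[C@H](C2CCCCC2)O1)[C@H](OCc1ccccc1)[C@@H](c1cc2c(c(OCc3ccccc3)c1OCc1ccccc1)O[C@H](c1ccc(OCc3ccccc3)cc1)[C@H](OCc1ccccc1)[C@@H]2OCc1ccccc1)c1ccc(OCc2ccccc2)c(OCc2ccccc2)c1Br | intermediate
27 | (1R,2S,3S)-Bot-CH(ArBr)-CH(OBn)-CH(BnOAr)-Bdch (C1 on boron; key-step product) | C(c1ccccc1)Oc1ccc(cc1)[C@@H](B1O[C@@H](C2CCCCC2)[C@H](C2CCCCC2)O1)[C@H](OCc1ccccc1)[C@@H](c1cc2c(c(OCc3ccccc3)c1OCc1ccccc1)O[C@H](c1ccc(OCc3ccccc3)cc1)[C@H](OCc1ccccc1)[C@@H]2OCc1ccccc1)c1ccc(OCc2ccccc2)c(OCc2ccccc2)c1Br | intermediate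
28 | (1R,2R,3S)-2-(benzyloxy)-1-[4-(benzyloxy)phenyl]-3-ArBr-3-Bot-propan-1-ol | O[C@H](c1ccc(OCc2ccccc2)cc1)[C@H](OCc1ccccc1)[C@@H](c1cc2c(c(OCc3ccccc3)c1OCc1ccccc1)O[C@H](c1ccc(OCc3ccccc3)cc1)[C@H](OCc1ccccc1)[C@@H]2OCc1ccccc1)c1ccc(OCc2ccccc2)c(OCc2ccccc2)c1Br | intermediate
29 | protected dimer: middle unit (2R,3R)-3,7,8-tris(benzyloxy)-2-[4-(benzyloxy)phenyl]chroman-4-yl, bonded through C4 (trans to O3 and to the C2 aryl group) to C6 of bottom unit 19 | c1cc2c(c(OCc3ccccc3)c1OCc1ccccc1)O[C@H](c1ccc(OCc3ccccc3)cc1)[C@H](OCc1ccccc1)[C@H]2c1cc2c(c(OCc3ccccc3)c1OCc1ccccc1)O[C@H](c1ccc(OCc3ccccc3)cc1)[C@H](OCc1ccccc1)[C@@H]2OCc1ccccc1 | intermediate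
30 | Dim-Br (29 with Br at C6 of the middle unit) | Brc1cc2c(c(OCc3ccccc3)c1OCc1ccccc1)O[C@H](c1ccc(OCc3ccccc3)cc1)[C@H](OCc1ccccc1)[C@H]2c1cc2c(c(OCc3ccccc3)c1OCc1ccccc1)O[C@H](c1ccc(OCc3ccccc3)cc1)[C@H](OCc1ccccc1)[C@@H]2OCc1ccccc1 | intermediate
31 | Dim-Li | [Li]c1cc2c(c(OCc3ccccc3)c1OCc1ccccc1)O[C@H](c1ccc(OCc3ccccc3)cc1)[C@H](OCc1ccccc1)[C@H]2c1cc2c(c(OCc3ccccc3)c1OCc1ccccc1)O[C@H](c1ccc(OCc3ccccc3)cc1)[C@H](OCc1ccccc1)[C@@H]2OCc1ccccc1 | intermediate
32 | (R)-Dim-CHCl-Bdch | Cl[C@H](B1O[C@@H](C2CCCCC2)[C@H](C2CCCCC2)O1)c1cc2c(c(OCc3ccccc3)c1OCc1ccccc1)O[C@H](c1ccc(OCc3ccccc3)cc1)[C@H](OCc1ccccc1)[C@H]2c1cc2c(c(OCc3ccccc3)c1OCc1ccccc1)O[C@H](c1ccc(OCc3ccccc3)cc1)[C@H](OCc1ccccc1)[C@@H]2OCc1ccccc1 | intermediate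
33 | (S)-Dim-CH(ArBr)-Bdch | B1(O[C@@H](C2CCCCC2)[C@H](C2CCCCC2)O1)[C@@H](c1cc2c(c(OCc3ccccc3)c1OCc1ccccc1)O[C@H](c1ccc(OCc3ccccc3)cc1)[C@H](OCc1ccccc1)[C@H]2c1cc2c(c(OCc3ccccc3)c1OCc1ccccc1)O[C@H](c1ccc(OCc3ccccc3)cc1)[C@H](OCc1ccccc1)[C@@H]2OCc1ccccc1)c1ccc(OCc2ccccc2)c(OCc2ccccc2)c1Br | intermediate
34 | (1R,2S)-Dim-CH(ArBr)-CHCl-Bdch | Cl[C@H](B1O[C@@H](C2CCCCC2)[C@H](C2CCCCC2)O1)[C@@H](c1cc2c(c(OCc3ccccc3)c1OCc1ccccc1)O[C@H](c1ccc(OCc3ccccc3)cc1)[C@H](OCc1ccccc1)[C@H]2c1cc2c(c(OCc3ccccc3)c1OCc1ccccc1)O[C@H](c1ccc(OCc3ccccc3)cc1)[C@H](OCc1ccccc1)[C@@H]2OCc1ccccc1)c1ccc(OCc2ccccc2)c(OCc2ccccc2)c1Br | intermediate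
35 | (1S,2S)-Dim-CH(ArBr)-CH(OBn)-Bdch | B1(O[C@@H](C2CCCCC2)[C@H](C2CCCCC2)O1)[C@H](OCc1ccccc1)[C@@H](c1cc2c(c(OCc3ccccc3)c1OCc1ccccc1)O[C@H](c1ccc(OCc3ccccc3)cc1)[C@H](OCc1ccccc1)[C@H]2c1cc2c(c(OCc3ccccc3)c1OCc1ccccc1)O[C@H](c1ccc(OCc3ccccc3)cc1)[C@H](OCc1ccccc1)[C@@H]2OCc1ccccc1)c1ccc(OCc2ccccc2)c(OCc2ccccc2)c1Br | intermediate
36 | (1R,2R,3S)-Dim-CH(ArBr)-CH(OBn)-CHCl-Bdch | Cl[C@H](B1O[C@@H](C2CCCCC2)[C@H](C2CCCCC2)O1)[C@H](OCc1ccccc1)[C@@H](c1cc2c(c(OCc3ccccc3)c1OCc1ccccc1)O[C@H](c1ccc(OCc3ccccc3)cc1)[C@H](OCc1ccccc1)[C@H]2c1cc2c(c(OCc3ccccc3)c1OCc1ccccc1)O[C@H](c1ccc(OCc3ccccc3)cc1)[C@H](OCc1ccccc1)[C@@H]2OCc1ccccc1)c1ccc(OCc2ccccc2)c(OCc2ccccc2)c1Br | intermediate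
37 | (1R,2S,3S)-Dim-CH(ArBr)-CH(OBn)-CH(BnOAr)-Bdch | C(c1ccccc1)Oc1ccc(cc1)[C@@H](B1O[C@@H](C2CCCCC2)[C@H](C2CCCCC2)O1)[C@H](OCc1ccccc1)[C@@H](c1cc2c(c(OCc3ccccc3)c1OCc1ccccc1)O[C@H](c1ccc(OCc3ccccc3)cc1)[C@H](OCc1ccccc1)[C@H]2c1cc2c(c(OCc3ccccc3)c1OCc1ccccc1)O[C@H](c1ccc(OCc3ccccc3)cc1)[C@H](OCc1ccccc1)[C@@H]2OCc1ccccc1)c1ccc(OCc2ccccc2)c(OCc2ccccc2)c1Br | intermediate
38 | (1R,2R,3S)-2-(benzyloxy)-1-[4-(benzyloxy)phenyl]-3-ArBr-3-Dim-propan-1-ol | O[C@H](c1ccc(OCc2ccccc2)cc1)[C@H](OCc1ccccc1)[C@@H](c1cc2c(c(OCc3ccccc3)c1OCc1ccccc1)O[C@H](c1ccc(OCc3ccccc3)cc1)[C@H](OCc1ccccc1)[C@H]2c1cc2c(c(OCc3ccccc3)c1OCc1ccccc1)O[C@H](c1ccc(OCc3ccccc3)cc1)[C@H](OCc1ccccc1)[C@@H]2OCc1ccccc1)c1ccc(OCc2ccccc2)c(OCc2ccccc2)c1Br | intermediate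
39 | protected trimer (thirteen benzyl ethers): top unit (2R,3R)-3,7,8-tris(benzyloxy)-2-[4-(benzyloxy)phenyl]chroman-4-yl bonded through C4 (trans to O3) to C6 of the middle unit of 29 | c1cc2c(c(OCc3ccccc3)c1OCc1ccccc1)O[C@H](c1ccc(OCc3ccccc3)cc1)[C@H](OCc1ccccc1)[C@H]2c1cc2c(c(OCc3ccccc3)c1OCc1ccccc1)O[C@H](c1ccc(OCc3ccccc3)cc1)[C@H](OCc1ccccc1)[C@H]2c1cc2c(c(OCc3ccccc3)c1OCc1ccccc1)O[C@H](c1ccc(OCc3ccccc3)cc1)[C@H](OCc1ccccc1)[C@@H]2OCc1ccccc1 | intermediate
40 | target (CNP0140823.1): top and middle units (2R,3R,4S), bottom unit (2R,3R,4R) | Oc1ccc([C@H]2Oc3c(ccc(O)c3O)[C@H](c3cc4c(c(O)c3O)O[C@H](c3ccc(O)cc3)[C@H](O)[C@H]4c3cc4c(c(O)c3O)O[C@H](c3ccc(O)cc3)[C@H](O)[C@@H]4O)[C@H]2O)cc1 | target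

## Step count and least certain steps

Total step count: 24. Longest linear sequence: 21 steps (1, 2, 5–7, 9–24). Steps 3 and 4 (to 8) and step 8 (to 15) are side branches that join the main line at steps 6 and 9. Steps 3 and 5 are reagent preparations whose products cannot be stored, so each is run again before every step that consumes 5 or 9.

Step 15 (key step; the same operation recurs as steps 9 and 21). The most likely failure is incomplete insertion of the carbenoid at a crowded, α-oxygenated boron: 5 decomposes above about −80 °C while ate-complex formation is slowed by the diarylmethyl group. The second risk is β-elimination of the C3 benzyloxy group from the aryl ate complex in competition with the aryl shift. The fallback sets out from 25 and returns at 28, with C2 set by substrate control instead of by the diol. Compound 25 is homologated with (chloromethyl)lithium (ICH2Cl, nBuLi, THF, −78 °C → rt; a CH2 insertion that leaves no α-leaving group behind) to the primary boronic ester (4S,5S)-2-[(2S,3S)-2-(benzyloxy)-3-ArBr-3-Bot-propyl]-4,5-dicyclohexyl-1,3,2-dioxaborolane F1. Alkaline H2O2 gives the primary alcohol (2R,3S)-2-(benzyloxy)-3-ArBr-3-Bot-propan-1-ol F2. Dess–Martin oxidation gives the α-benzyloxy aldehyde (2R,3S)-2-(benzyloxy)-3-ArBr-3-Bot-propanal F3. Addition of 15 in the presence of MgBr2·OEt2 (CH2Cl2/Et2O, −78 °C) under Cram chelation control should give the syn (1R,2R) alcohol 28.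

Step 13 (repeated as step 19; step 6 is the small-fragment analogue). The most likely failure is unclean ate-complex formation, because the aryllithium can abstract the acidic proton of 8 or add twice to boron. The second risk is loss of configurational purity at the new benzylic carbon by chloride exchange or reversible ionisation of the electron-rich chloride 22 before 9 transfers its aryl group; immediate capture at low temperature and zinc-bound chloride limit this. The fallback sets out from 20 and returns at 22, building the ate complex from the carbenoid side with no aryllithium. Palladium-catalysed borylation of 20 with tetrahydroxydiboron (Pd(OAc)2, XPhos, KOAc, EtOH, 80 °C) gives the boronic acid Bot-B(OH)2 F4. Esterification with 6 (MgSO4, Et2O) gives the arylboronic ester Bot-Bdch F5. Treatment of F5 with 5 (fresh from step 3, −100 °C) and ZnCl2 gives 22, which is carried on with 9 to 23 as in step 13.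

Step 17 (and its analogues, steps 11 and 23). The most likely failure is β-hydride elimination from the divalent palladium alkoxide, which oxidises the benzylic alcohol to the ketone and reduces the C–Br bond. This is favoured here because oxidative addition and reductive elimination at a bromide flanked by two ortho substituents are slow. The fallback sets out from 28 and returns at 29 without any new compound (F0). It replaces the palladium cycle by an Ullmann-type etherification through a monovalent copper alkoxide, which has no comparable β-hydride pathway (CuI, 3,4,7,8-tetramethyl-1,10-phenanthroline, Cs2CO3, toluene, 110 °C).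

Step 24. The most likely failure is hydrogenolytic loss of the bottom C4 hydroxyl once the para phenol at C7 is free, while the hindered aliphatic benzyl ethers are still being cleaved. Incomplete cleavage and air oxidation of the polyphenol on the catalyst are further risks. The fallback sets out from 39 and returns at 40 and keeps the A rings electron-poor during the critical reduction. Hydrogenolysis in a non-protic medium (H2, Pd/C, EtOAc/THF, rt), stopped when the nine aryl ethers have gone, gives the nonaphenol that keeps the four aliphatic benzyl ethers (3-O of each unit and bottom 4-O) F6. Ac2O/pyridine gives its nona-acetate F7. H2 over Pd(OH)2/C (EtOAc/MeOH) then removes the four aliphatic benzyl ethers to give the nona-acetate tetraol F8; with C7 acetylated the bottom C4–O bond is no longer activated by a para phenol. Hydrazine hydrate (THF/MeOH, 0 °C, under argon) finally cleaves the nine aryl acetates to give 40.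

## Further compounds

F1 | step 15 | (4S,5S)-2-[(2S,3S)-2-(benzyloxy)-3-ArBr-3-Bot-propyl]-4,5-dicyclohexyl-1,3,2-dioxaborolane | B1(O[C@@H](C2CCCCC2)[C@H](C2CCCCC2)O1)C[C@H](OCc1ccccc1)[C@@H](c1cc2c(c(OCc3ccccc3)c1OCc1ccccc1)O[C@H](c1ccc(OCc3ccccc3)cc1)[C@H](OCc1ccccc1)[C@@H]2OCc1ccccc1)c1ccc(OCc2ccccc2)c(OCc2ccccc2)c1Br
F2 | step 15 | (2R,3S)-2-(benzyloxy)-3-ArBr-3-Bot-propan-1-ol | OC[C@H](OCc1ccccc1)[C@@H](c1cc2c(c(OCc3ccccc3)c1OCc1ccccc1)O[C@H](c1ccc(OCc3ccccc3)cc1)[C@H](OCc1ccccc1)[C@@H]2OCc1ccccc1)c1ccc(OCc2ccccc2)c(OCc2ccccc2)c1Br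
F3 | step 15 | (2R,3S)-2-(benzyloxy)-3-ArBr-3-Bot-propanal | O=C[C@H](OCc1ccccc1)[C@@H](c1cc2c(c(OCc3ccccc3)c1OCc1ccccc1)O[C@H](c1ccc(OCc3ccccc3)cc1)[C@H](OCc1ccccc1)[C@@H]2OCc1ccccc1)c1ccc(OCc2ccccc2)c(OCc2ccccc2)c1Br
F4 | step 13 | Bot-B(OH)2, [(2R,3R,4R)-3,4,7,8-tetrakis(benzyloxy)-2-[4-(benzyloxy)phenyl]chroman-6-yl]boronic acid | OB(O)c1cc2c(c(OCc3ccccc3)c1OCc1ccccc1)O[C@H](c1ccc(OCc3ccccc3)cc1)[C@H](OCc1ccccc1)[C@@H]2OCc1ccccc1
F5 | step 13 | Bot-Bdch, the (S,S)-1,2-dicyclohexylethanediol ester of F4 | B1(O[C@@H](C2CCCCC2)[C@H](C2CCCCC2)O1)c1cc2c(c(OCc3ccccc3)c1OCc1ccccc1)O[C@H](c1ccc(OCc3ccccc3)cc1)[C@H](OCc1ccccc1)[C@@H]2OCc1ccccc1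
F0 | step 17 | none | none
F6 | step 24 | trimer with nine free phenols and four aliphatic benzyl ethers (3-O of each unit, bottom 4-O) | Oc1ccc([C@H]2Oc3c(ccc(O)c3O)[C@H](c3cc4c(c(O)c3O)O[C@H](c3ccc(O)cc3)[C@H](OCc5ccccc5)[C@H]4c3cc4c(c(O)c3O)O[C@H](c3ccc(O)cc3)[C@H](OCc5ccccc5)[C@@H]4OCc5ccccc5)[C@H]2OCc5ccccc5)cc1
F7 | step 24 | nona-acetate of F6 | CC(=O)Oc1ccc([C@H]2Oc3c(ccc(OC(C)=O)c3OC(C)=O)[C@H](c3cc4c(c(OC(C)=O)c3OC(C)=O)O[C@H](c3ccc(OC(C)=O)cc3)[C@H](OCc5ccccc5)[C@H]4c3cc4c(c(OC(C)=O)c3OC(C)=O)O[C@H](c3ccc(OC(C)=O)cc3)[C@H](OCc5ccccc5)[C@@H]4OCc5ccccc5)[C@H]2OCc5ccccc5)cc1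
F8 | step 24 | nona-O-acetyl trimer with free 3-OH groups and free bottom 4-OH | CC(=O)Oc1ccc([C@H]2Oc3c(ccc(OC(C)=O)c3OC(C)=O)[C@H](c3cc4c(c(OC(C)=O)c3OC(C)=O)O[C@H](c3ccc(OC(C)=O)cc3)[C@H](O)[C@H]4c3cc4c(c(OC(C)=O)c3OC(C)=O)O[C@H](c3ccc(OC(C)=O)cc3)[C@H](O)[C@@H]4O)[C@H]2O)cc1
A1 | alternative 1 | benzhydrol: [3,4-bis(benzyloxy)-2-(vinyloxy)phenyl](protected dimer-6-yl)methanol, bottom 3,4-diol as cyclic carbonate, carbinol configuration undefined | OC(c3cc4c(c(OCc5ccccc5)c3OCc5ccccc5)O[C@H](c3ccc(OCc5ccccc5)cc3)[C@H](OCc5ccccc5)[C@H]4c3cc4c(c(OCc5ccccc5)c3OCc5ccccc5)O[C@H](c3ccc(OCc5ccccc5)cc3)[C@H](O6)[C@@H]4OC6=O)c3ccc(OCc5ccccc5)c(OCc5ccccc5)c3OC=C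
A2 | alternative 1 | top-unit 4-aryl-7,8-bis(benzyloxy)-4H-chromene on the protected dimer (bottom 3,4-carbonate) | C2=C[C@@H](c3cc4c(c(OCc5ccccc5)c3OCc5ccccc5)O[C@H](c3ccc(OCc5ccccc5)cc3)[C@H](OCc5ccccc5)[C@H]4c3cc4c(c(OCc5ccccc5)c3OCc5ccccc5)O[C@H](c3ccc(OCc5ccccc5)cc3)[C@H](O6)[C@@H]4OC6=O)c3ccc(OCc5ccccc5)c(OCc5ccccc5)c3O2
A3 | alternative 2 | (E)-3-(protected dimer-6-yl)prop-2-enal (bottom 3,4-acetonide) | O=C/C=C/c3cc4c(c(OCc5ccccc5)c3OCc5ccccc5)O[C@H](c3ccc(OCc5ccccc5)cc3)[C@H](OCc5ccccc5)[C@H]4c3cc4c(c(OCc5ccccc5)c3OCc5ccccc5)O[C@H](c3ccc(OCc5ccccc5)cc3)[C@H](O6)[C@@H]4OC6(C)C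
A4 | alternative 2 | cyclohexane-1,2-dione | O=C1CCCCC1=O
A5 | alternative 2 | top-unit 4-aryl-2-hydroxy-2,3,4,5,6,7-hexahydro-8H-chromen-8-one on the protected dimer | OC1C[C@@H](c3cc4c(c(OCc5ccccc5)c3OCc5ccccc5)O[C@H](c3ccc(OCc5ccccc5)cc3)[C@H](OCc5ccccc5)[C@H]4c3cc4c(c(OCc5ccccc5)c3OCc5ccccc5)O[C@H](c3ccc(OCc5ccccc5)cc3)[C@H](O6)[C@@H]4OC6(C)C)C2=C(O1)C(=O)CCC2
A6 | alternative 3 | mesylate: 6,7-bis(benzyloxy)-2,3-dihydrobenzofuran carrying the protected dimer at C3 and a (mesyloxy)[4-(pivaloyloxy)phenyl]methyl group at C2 | CC(C)(C)C(=O)Oc1ccc([C@H](OS(C)(=O)=O)[C@H]2Oc3c(ccc(OCc5ccccc5)c3OCc5ccccc5)[C@@H]2c3cc4c(c(OCc5ccccc5)c3OCc5ccccc5)O[C@H](c3ccc(OCc5ccccc5)cc3)[C@H](OCc5ccccc5)[C@H]4c3cc4c(c(OCc5ccccc5)c3OCc5ccccc5)O[C@H](c3ccc(OCc5ccccc5)cc3)[C@H](O6)[C@@H]4OC6(C)C)cc1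
A7 | alternative 3 | protected trimer, top unit as 3-O-acetate and 4'-O-pivalate | CC(C)(C)C(=O)Oc1ccc([C@H]2Oc3c(ccc(OCc5ccccc5)c3OCc5ccccc5)[C@H](c3cc4c(c(OCc5ccccc5)c3OCc5ccccc5)O[C@H](c3ccc(OCc5ccccc5)cc3)[C@H](OCc5ccccc5)[C@H]4c3cc4c(c(OCc5ccccc5)c3OCc5ccccc5)O[C@H](c3ccc(OCc5ccccc5)cc3)[C@H](O6)[C@@H]4OC6(C)C)[C@H]2OC(C)=O)cc1
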